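**Retrosynthetic overview**
1. Feature: the benzene ring C4a–C5–C6–C7–C8–C8a is a hydroquinone monoether (O1 on C8a para to the C6–OH, CH3 on C8, H on C5 and C7). It is fused through C4a–C8a to the dihydropyran O1–C2–C3–C4. An alkenyl(alkoxy)carbene, an alkyne and one CO assemble exactly this pattern, and O1–C2–C3–C4 serves as a built-in tether.
2. Side chain (last): C7'–C8' comes from SAMP-hydrazone alkylation of the C8'–C12' (R)-α-silyloxy ethyl ketone with a C7' iodide, which sets C8'; C10' comes from an Evans–Davis hydroxylation. C5'–C6' comes from acetate alkylation of the C5' bromide made by SeO2 oxidation of the prenyl end.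
3. Key disconnection: C8a–C4a, C5–C6 and C6–C7, back to an open-chain (CO)5Cr=C8a(O1-tert-alkyl)(isopropenyl) complex that carries a terminal alkyne at the end of the tether.
4. Ring order: no ring exists before the key step. In it the dihydropyran closes first (alkyne insertion) and the benzene ring second (CO insertion, 6π closure), in one operation.
5. Precursor: O1–C8a by alkoxide/acyloxycarbene exchange, C4–C4a by acetylide displacement, C2 from Sharpless epoxidation of geraniol and Red-Al opening.

Key step: step 9

Assumption: the minor C2 enantiomer left by step 1 is taken to be removable after step 22, where it travels as a diastereomer of 39; locants are chroman O1–C8a and side chain C1'–C12' counted from C2.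

Step 1
Reactants: 1 geraniol
Product: 2 (2R,3R)-2,3-epoxygeraniol
Conditions: Ti(OiPr)4 (cat.), D-(−)-diethyl tartrate (cat.), t-BuOOH, 4 Å MS, CH2Cl2, −20 °C
Reagents that add atoms: tert-butyl hydroperoxide, CC(C)(C)OO
Why: Sharpless asymmetric epoxidation: the titanium–tartrate complex binds the allylic hydroxyl, so only the C2=C3 alkene reacts, and with the D-(−)-tartrate oxygen should reach the face that gives the (2R,3R)-epoxide, whose tertiary C3–O carbon becomes chroman C2.

Step 2
Reactants: 2 (2R,3R)-2,3-epoxygeraniol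
Product: 3 (3R)-3,7-dimethyloct-6-ene-1,3-diol
Conditions: Red-Al, THF, 0 °C → rt
Reagents that add atoms: none
Why: Hydroxyl-directed reductive opening of a 2,3-epoxy alcohol: the aluminate bound to the C1 oxygen delivers hydride intramolecularly to C2, so the 1,3-diol should form while the tertiary C–O bond and its (R) configuration are not touched.

Step 3
Reactants: 3 (3R)-3,7-dimethyloct-6-ene-1,3-diol
Product: 4 (3R)-3-hydroxy-3,7-dimethyloct-6-enyl 4-methylbenzenesulfonate
Conditions: TsCl, Et3N, DMAP (cat.), CH2Cl2, 0 °C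
Reagents that add atoms: p-toluenesulfonyl chloride, Cc1ccc(cc1)S(=O)(=O)Cl
Why: Chemoselective sulfonylation: the primary hydroxyl reacts much faster than the hindered tertiary one, which turns C1 (later chroman C4) into an SN2 electrophile.

Step 4
Reactants: 4 (3R)-3-hydroxy-3,7-dimethyloct-6-enyl 4-methylbenzenesulfonate
Product: 5 (3R)-3,7-dimethyl-3-(triethylsilyloxy)oct-6-enyl 4-methylbenzenesulfonate
Conditions: TESOTf, 2,6-lutidine, CH2Cl2, −78 → 0 °C
Reagents that add atoms: triethylsilyl trifluoromethanesulfonate, CC[Si](CC)(CC)OS(=O)(=O)C(F)(F)F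
Why: Silyl ether formation with the reactive triflate caps the tertiary hydroxyl, because its alkoxide would otherwise displace the γ-tosylate in a 4-exo-tet closure to an oxetane under the basic conditions of step 5.

Step 5
Reactants: 5 (3R)-3,7-dimethyl-3-(triethylsilyloxy)oct-6-enyl 4-methylbenzenesulfonate; 6 ethynyltrimethylsilane
Product: 8 [(5R)-5,9-dimethyl-5-(triethylsilyloxy)dec-8-en-1-ynyl]trimethylsilane, via lithium trimethylsilylacetylide 7 (not isolated)
Conditions: 6, n-BuLi, THF, −78 °C; then 5, DMPU, −78 °C → rt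
Reagents that add atoms: none
Why: SN2 alkylation of a lithium acetylide by a primary tosylate in a dipolar aprotic co-solvent forms the C4–C4a bond, the C-silyl group keeping the acetylide monofunctional and the stereocentre remaining a spectator.

Step 6
Reactants: 8 [(5R)-5,9-dimethyl-5-(triethylsilyloxy)dec-8-en-1-ynyl]trimethylsilane
Product: 9 (5R)-5,9-dimethyldec-8-en-1-yn-5-ol
Conditions: TBAF, THF, rt
Reagents that add atoms: none
Why: Fluoride-induced desilylation cleaves the alkynyl C–Si and the O–Si bond in one operation, driven by the strong Si–F bond, and leaves alkene and stereocentre untouched.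

Step 7
Reactants: 10 2-bromopropene; 11 chromium hexacarbonyl
Product: 14 tetramethylammonium pentacarbonyl(2-methyl-1-oxidoprop-2-enylidene)chromate, via isopropenyllithium 12 (not isolated), via lithium acylchromate 13 (not isolated)
Conditions: 10, t-BuLi (2 equiv), Et2O, −78 °C; 11, Et2O, 0 °C → rt; Me4NBr, degassed H2O
Reagents that add atoms: tetramethylammonium bromide, C[N+](C)(C)C.[Br-]
Why: First half of the Fischer carbene synthesis: halogen–lithium exchange and addition of the alkenyllithium to a CO ligand give the acylchromate, and cation metathesis should give a crystalline, storable salt that can be O-acylated cleanly.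

Step 8
Reactants: 14 tetramethylammonium pentacarbonyl(2-methyl-1-oxidoprop-2-enylidene)chromate; 9 (5R)-5,9-dimethyldec-8-en-1-yn-5-ol
Product: 17 pentacarbonyl{1-[(5R)-5,9-dimethyldec-8-en-1-yn-5-yloxy]-2-methylprop-2-enylidene}chromium(0), via pivaloyloxycarbene complex 15 (not isolated), via lithium alkoxide 16 (not isolated)
Conditions: 14 (excess), t-BuCOCl, CH2Cl2, −40 °C; separately 9, n-BuLi (1 equiv), THF, −78 °C; combine, −78 → −20 °C; rapid filtration through silica (hexane, Ar)
Reagents that add atoms: none
Why: Proposed new method: O-acylation of the acylchromate gives an acyloxycarbene, the isolobal counterpart of a mixed anhydride, whose carbene carbon takes up O-nucleophiles by addition–elimination with loss of carboxylate; this exchange (closest known type: alcoholysis of acyloxycarbene complexes) is established for primary and secondary alcohols and is extended here to a tertiary oxygen by using the pre-formed lithium alkoxide, as in the making of tert-alkyl esters from acid chlorides and lithium tert-alkoxides, while the pivaloyl group blocks attack at the acyl C=O, the twisted α-methylvinyl group is a poor Michael acceptor, no acid is released that could ionise the tertiary C2–O1 bond, and that bond is never broken, so C2 keeps its configuration.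

Step 9
Reactants: 17 pentacarbonyl{1-[(5R)-5,9-dimethyldec-8-en-1-yn-5-yloxy]-2-methylprop-2-enylidene}chromium(0)
Product: 19 (2R)-2,8-dimethyl-2-(4-methylpent-3-enyl)chroman-6-ol, via tricarbonylchromium arene complex 18 (not isolated)
Conditions: degassed t-BuOMe (0.005 M), 55 °C, Ar; then air, Et2O–MeCN, rt
Reagents that add atoms: none
Why: Thermal loss of a cis-CO opens a site for the tethered alkyne, which inserts into the Cr=C8a bond through its internal carbon (C8a–C4a), CO then migrates to the new carbene carbon C5 (C5–C6), and the resulting dienylketene closes C6–C7 and enolises to the phenol, first as its Cr(CO)3 complex 18, which air strips. The closest known reaction type is the intramolecular Dötz benzannulation of alkoxycarbene complexes that carry the alkyne on the carbene oxygen. The dihydropyran ring (O1–C2–C3–C4–C4a–C8a) closes in a 6-exo-dig sense during the insertion, and the benzene ring closes by a thermal disrotatory 6π electrocyclisation of the C7=C8–C8a=C4a–C5=C6=O dienylketene followed by tautomerisation. No stereocentre is formed: the four bonds of C2 stay intact, and the planar chirality of 18 disappears on decomplexation. The step needs a regiochemistry opposite to the intrinsic one of terminal alkynes (substituent next to the new OH), and the C2–C3–C4 tether enforces it, because the other orientation would lead to a strained bridged arene, while the endocyclic C4a=C8a bond also holds the isopropenyl group cis to C5 as the closure requires. It also needs alkyne over C3'=C4' alkene, intramolecular over intermolecular insertion and phenol over five-ring formation, which the hindered trisubstituted alkene, high dilution and the alkenyl–chromium combination should secure, and the weakly polar ether at moderate temperature limits ionisation of the tertiary alkoxy group.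

Step 10
Reactants: 19 (2R)-2,8-dimethyl-2-(4-methylpent-3-enyl)chroman-6-ol
Product: 20 (2R)-6-(tert-butyldimethylsilyloxy)-2,8-dimethyl-2-(4-methylpent-3-enyl)chroman
Conditions: TBSCl, imidazole, DMF, rt
Reagents that add atoms: tert-butyldimethylsilyl chloride, CC(C)(C)[Si](C)(C)Cl
Why: Standard imidazole-promoted phenol silylation masks the acidic and oxidation-prone C6–OH for the oxidising and strongly basic steps that follow.

Step 11
Reactants: 20 (2R)-6-(tert-butyldimethylsilyloxy)-2,8-dimethyl-2-(4-methylpent-3-enyl)chroman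
Product: 21 (2E)-5-[(2R)-6-(tert-butyldimethylsilyloxy)-2,8-dimethylchroman-2-yl]-2-methylpent-2-en-1-ol
Conditions: SeO2 (cat.), t-BuOOH, salicylic acid (cat.), CH2Cl2, 0 °C → rt, stopped at partial conversion, 20 recycled
Reagents that add atoms: tert-butyl hydroperoxide, CC(C)(C)OO
Why: Riley allylic oxidation (ene reaction, then [2,3]-sigmatropic shift of the allylseleninic acid) attacks a trisubstituted alkene at the methyl group trans to the chain, so C5' should be hydroxylated with the (E) geometry kept, the silylated arene and its benzylic positions being less reactive.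

Step 12
Reactants: 21 (2E)-5-[(2R)-6-(tert-butyldimethylsilyloxy)-2,8-dimethylchroman-2-yl]-2-methylpent-2-en-1-ol
Product: 22 (2R)-2-[(3E)-5-bromo-4-methylpent-3-enyl]-6-(tert-butyldimethylsilyloxy)-2,8-dimethylchroman
Conditions: CBr4, PPh3, CH2Cl2, 0 °C
Reagents that add atoms: carbon tetrabromide, BrC(Br)(Br)Br
Why: Appel reaction: SN2 displacement of the oxyphosphonium group by bromide under neutral conditions should give the primary allylic bromide without allylic transposition or E/Z loss.

Step 13
Reactants: 22 (2R)-2-[(3E)-5-bromo-4-methylpent-3-enyl]-6-(tert-butyldimethylsilyloxy)-2,8-dimethylchroman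
Product: 23 ethyl (4E)-7-[(2R)-6-(tert-butyldimethylsilyloxy)-2,8-dimethylchroman-2-yl]-4-methylhept-4-enoate
Conditions: EtOAc, LDA, THF, −78 °C; then 22, DMPU, −78 → −30 °C
Reagents that add atoms: ethyl acetate, CCOC(C)=O
Why: Ester enolate alkylation: the lithium enolate of ethyl acetate attacks the unhindered primary allylic carbon in an SN2 sense (the SN2' terminus C3' is more hindered) and so adds C6' and C7'.

Step 14
Reactants: 23 ethyl (4E)-7-[(2R)-6-(tert-butyldimethylsilyloxy)-2,8-dimethylchroman-2-yl]-4-methylhept-4-enoate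
Product: 24 (4E)-7-[(2R)-6-(tert-butyldimethylsilyloxy)-2,8-dimethylchroman-2-yl]-4-methylhept-4-en-1-ol
Conditions: DIBAL-H (excess), CH2Cl2, −78 → 0 °C; Rochelle salt
Reagents that add atoms: none
Why: Ester reduction with excess DIBAL-H ends at the primary alcohol and tolerates the aryl silyl ether and the alkene.

Step 15
Reactants: 24 (4E)-7-[(2R)-6-(tert-butyldimethylsilyloxy)-2,8-dimethylchroman-2-yl]-4-methylhept-4-en-1-ol
Product: 25 (2R)-6-(tert-butyldimethylsilyloxy)-2-[(3E)-7-iodo-4-methylhept-3-enyl]-2,8-dimethylchroman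
Conditions: I2, PPh3, imidazole, CH2Cl2, 0 °C
Reagents that add atoms: iodine, II
Why: Garegg–Samuelsson (Appel-type) iodination converts the primary alcohol by SN2 into the unhindered C7' iodide needed as alkylating agent.

Step 16
Reactants: 26 4-methylpent-3-enoic acid; 27 (4R)-4-benzyl-1,3-oxazolidin-2-one
Product: 30 (4R)-4-benzyl-3-(4-methylpent-3-enoyl)-1,3-oxazolidin-2-one, via mixed pivalic anhydride 28 (not isolated), via lithiated oxazolidinone 29 (not isolated)
Conditions: 26, t-BuCOCl, Et3N, THF, −20 °C; 27, n-BuLi, THF, −78 °C; combine, −78 → 0 °C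
Reagents that add atoms: none
Why: N-Acylation of the Evans auxiliary by way of the mixed anhydride: the lithiated carbamate nitrogen attacks the less hindered acyl carbon at low temperature, at which the β,γ-alkene should not move into conjugation.

Step 17
Reactants: 30 (4R)-4-benzyl-3-(4-methylpent-3-enoyl)-1,3-oxazolidin-2-one
Product: 32 (4R)-4-benzyl-3-[(2R)-2-hydroxy-4-methylpent-3-enoyl]-1,3-oxazolidin-2-one, via sodium dienolate 31 (not isolated)
Conditions: NaHMDS, THF, −78 °C; 2-(phenylsulfonyl)-3-phenyloxaziridine, −78 °C; AcOH quench at −78 °C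
Reagents that add atoms: 2-(phenylsulfonyl)-3-phenyloxaziridine, O=S(=O)(N1OC1c1ccccc1)c1ccccc1
Why: Evans–Davis asymmetric enolate hydroxylation: the chelated (Z)-sodium dienolate is attacked by the N-sulfonyloxaziridine at its α-carbon from the face opposite to the benzyl group of the (R)-auxiliary, which should set the later C10' as (R) and leave the alkene in the β,γ-position.

Step 18
Reactants: 32 (4R)-4-benzyl-3-[(2R)-2-hydroxy-4-methylpent-3-enoyl]-1,3-oxazolidin-2-one
Product: 33 (2R)-2-hydroxy-N-methoxy-N,4-dimethylpent-3-enamide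
Conditions: MeONHMe·HCl, AlMe3, CH2Cl2, −10 → 0 °C
Reagents that add atoms: N,O-dimethylhydroxylamine hydrochloride, CNOC.Cl
Why: Weinreb transamidation with the aluminium amide, helped by chelation to the free α-hydroxyl, cleaves the exocyclic imide carbonyl, frees the auxiliary and does not touch the α-stereocentre.

Step 19
Reactants: 33 (2R)-2-hydroxy-N-methoxy-N,4-dimethylpent-3-enamide
Product: 34 (2R)-2-(tert-butyldimethylsilyloxy)-N-methoxy-N,4-dimethylpent-3-enamide
Conditions: TBSCl, imidazole, DMF, rt
Reagents that add atoms: tert-butyldimethylsilyl chloride, CC(C)(C)[Si](C)(C)Cl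
Why: Silylation puts on the C10' oxygen a group that tolerates Grignard reagent, lithium amide and aqueous oxalic acid and that leaves at the end with buffered fluoride, so that no basic ester cleavage next to the epimerisable α-ketol is needed.

Step 20
Reactants: 34 (2R)-2-(tert-butyldimethylsilyloxy)-N-methoxy-N,4-dimethylpent-3-enamide
Product: 35 (4R)-4-(tert-butyldimethylsilyloxy)-6-methylhept-5-en-3-one
Conditions: EtMgBr, THF, 0 °C
Reagents that add atoms: ethylmagnesium bromide, CC[Mg]Br
Why: Weinreb ketone synthesis: the chelated tetrahedral magnesium adduct survives until work-up, so a single ethyl group is added, and allylic 1,3-strain keeps the C10'–H bond in the alkene plane and thereby poorly acidic.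

Step 21
Reactants: 35 (4R)-4-(tert-butyldimethylsilyloxy)-6-methylhept-5-en-3-one; 36 (S)-1-amino-2-(methoxymethyl)pyrrolidine (SAMP)
Product: 37 SAMP hydrazone of 35 (C=N geometry not defined)
Conditions: 36, 4 Å MS, cyclohexane, 60 °C
Reagents that add atoms: none
Why: Hydrazone condensation under neutral, water-scavenging conditions attaches the auxiliary without acid or base that could enolise towards C10'.

Step 22
Reactants: 37 SAMP hydrazone of 35; 25 (2R)-6-(tert-butyldimethylsilyloxy)-2-[(3E)-7-iodo-4-methylhept-3-enyl]-2,8-dimethylchroman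
Product: 39 SAMP hydrazone of the (2R,3'E,8'S,10'R)-bis-silyl ketone 40, via lithium azaenolate 38 (not isolated)
Conditions: 37, LDA, THF, 0 °C; then 25, −95 °C → rt
Reagents that add atoms: none
Why: Enders SAMP-hydrazone alkylation: kinetic deprotonation on the less substituted ethyl side gives the methoxy-chelated lithium azaenolate, whose open face is attacked by the primary iodide in an SN2 reaction, so the auxiliary should set C8' as (S), and no oxygen is ever placed on C7', whose radical removal would create a 5-hexenyl-type radical facing the C11'=C12' alkene.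

Step 23
Reactants: 39 SAMP hydrazone of the bis-silyl ketone
Product: 40 (4R,6S,10E)-4-(tert-butyldimethylsilyloxy)-13-[(2R)-6-(tert-butyldimethylsilyloxy)-2,8-dimethylchroman-2-yl]-2,6,10-trimethyltrideca-2,10-dien-5-one
Conditions: sat. aq. oxalic acid, Et2O, rt
Reagents that add atoms: water, O
Why: Mild biphasic hydrazone hydrolysis with oxalic acid protonates and extracts the auxiliary as its salt, a method known to spare α-stereocentres, alkenes and silyl ethers.

Step 24
Reactants: 40 bis-silyl ketone
Product: 41 target, (4R,6S,10E)-4-hydroxy-13-[(2R)-6-hydroxy-2,8-dimethylchroman-2-yl]-2,6,10-trimethyltrideca-2,10-dien-5-one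
Conditions: TBAF, AcOH (1:1), THF, 0 °C → rt
Reagents that add atoms: none
Why: Fluoride desilylation buffered with acetic acid frees the phenol and the C10' alcohol at once without basic conditions, so the C8' and C10' centres that flank the ketone and the β,γ-position of the alkene should be preserved.

**Compound list**
1 | geraniol | CC(C)=CCC/C(C)=C/CO | starting material
2 | (2R,3R)-2,3-epoxygeraniol | CC(C)=CCC[C@@]1(C)O[C@@H]1CO | intermediate
3 | (3R)-3,7-dimethyloct-6-ene-1,3-diol | CC(C)=CCC[C@](O)(C)CCO | intermediate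
4 | (3R)-3-hydroxy-3,7-dimethyloct-6-enyl tosylate | CC(C)=CCC[C@](O)(C)CCOS(=O)(=O)c1ccc(C)cc1 | intermediate
5 | (3R)-3,7-dimethyl-3-(triethylsilyloxy)oct-6-enyl tosylate | CC(C)=CCC[C@](O[Si](CC)(CC)CC)(C)CCOS(=O)(=O)c1ccc(C)cc1 | intermediate
6 | ethynyltrimethylsilane | C#C[Si](C)(C)C | starting material
7 | lithium trimethylsilylacetylide | [Li]C#C[Si](C)(C)C | intermediate
8 | [(5R)-5,9-dimethyl-5-(triethylsilyloxy)dec-8-en-1-ynyl]trimethylsilane | CC(C)=CCC[C@](O[Si](CC)(CC)CC)(C)CCC#C[Si](C)(C)C | intermediate
9 | (5R)-5,9-dimethyldec-8-en-1-yn-5-ol | CC(C)=CCC[C@](O)(C)CCC#C | intermediate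
10 | 2-bromopropene | C=C(C)Br | starting material
11 | chromium hexacarbonyl | O=C=[Cr](=C=O)(=C=O)(=C=O)(=C=O)=C=O | starting material
12 | isopropenyllithium | [Li]C(C)=C | intermediate
13 | lithium pentacarbonyl(2-methyl-1-oxidoprop-2-enylidene)chromate | [Li+].CC(=C)C([O-])=[Cr](=C=O)(=C=O)(=C=O)(=C=O)=C=O | intermediate
14 | tetramethylammonium pentacarbonyl(2-methyl-1-oxidoprop-2-enylidene)chromate | C[N+](C)(C)C.CC(=C)C([O-])=[Cr](=C=O)(=C=O)(=C=O)(=C=O)=C=O | intermediate
15 | pentacarbonyl[2-methyl-1-(pivaloyloxy)prop-2-enylidene]chromium | CC(=C)C(OC(=O)C(C)(C)C)=[Cr](=C=O)(=C=O)(=C=O)(=C=O)=C=O | intermediate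
16 | lithium (5R)-5,9-dimethyldec-8-en-1-yn-5-olate | [Li+].CC(C)=CCC[C@]([O-])(C)CCC#C | intermediate
17 | pentacarbonyl{1-[(5R)-5,9-dimethyldec-8-en-1-yn-5-yloxy]-2-methylprop-2-enylidene}chromium(0) | CC(C)=CCC[C@](OC(C(C)=C)=[Cr](=C=O)(=C=O)(=C=O)(=C=O)=C=O)(C)CCC#C | intermediate
18 | tricarbonyl(η6-19)chromium, η6 bonding written as two components | CC(C)=CCC[C@]1(C)CCc2cc(O)cc(C)c2O1.O=C=[Cr](=C=O)=C=O | intermediate
19 | (2R)-2,8-dimethyl-2-(4-methylpent-3-enyl)chroman-6-ol | CC(C)=CCC[C@]1(C)CCc2cc(O)cc(C)c2O1 | intermediate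
20 | 6-O-TBS ether of 19 | CC(C)=CCC[C@]1(C)CCc2cc(O[Si](C)(C)C(C)(C)C)cc(C)c2O1 | intermediate
21 | (E)-C5' allylic alcohol | OC/C(C)=C/CC[C@]1(C)CCc2cc(O[Si](C)(C)C(C)(C)C)cc(C)c2O1 | intermediate
22 | (E)-C5' allylic bromide | BrC/C(C)=C/CC[C@]1(C)CCc2cc(O[Si](C)(C)C(C)(C)C)cc(C)c2O1 | intermediate
23 | C7' ethyl ester | CCOC(=O)CC/C(C)=C/CC[C@]1(C)CCc2cc(O[Si](C)(C)C(C)(C)C)cc(C)c2O1 | intermediate
24 | C7' primary alcohol | OCCC/C(C)=C/CC[C@]1(C)CCc2cc(O[Si](C)(C)C(C)(C)C)cc(C)c2O1 | intermediate
25 | C7' primary iodide | ICCC/C(C)=C/CC[C@]1(C)CCc2cc(O[Si](C)(C)C(C)(C)C)cc(C)c2O1 | intermediate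
26 | 4-methylpent-3-enoic acid | CC(C)=CCC(=O)O | starting material
27 | (4R)-4-benzyl-1,3-oxazolidin-2-one | O=C1N[C@H](Cc2ccccc2)CO1 | starting material
28 | 4-methylpent-3-enoic pivalic anhydride | CC(C)=CCC(=O)OC(=O)C(C)(C)C | intermediate
29 | N-lithio-(4R)-4-benzyl-1,3-oxazolidin-2-one | [Li]N1[C@H](Cc2ccccc2)COC1=O | intermediate
30 | (4R)-4-benzyl-3-(4-methylpent-3-enoyl)-1,3-oxazolidin-2-one | CC(C)=CCC(=O)N1[C@H](Cc2ccccc2)COC1=O | intermediate
31 | sodium (Z)-dienolate of 30 | CC(C)=C/C=C(\[O-])N1[C@H](Cc2ccccc2)COC1=O.[Na+] | intermediate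
32 | (4R)-4-benzyl-3-[(2R)-2-hydroxy-4-methylpent-3-enoyl]-1,3-oxazolidin-2-one | CC(C)=C[C@@H](O)C(=O)N1[C@H](Cc2ccccc2)COC1=O | intermediate
33 | (2R)-2-hydroxy-N-methoxy-N,4-dimethylpent-3-enamide | CC(C)=C[C@@H](O)C(=O)N(C)OC | intermediate
34 | (2R)-2-(tert-butyldimethylsilyloxy)-N-methoxy-N,4-dimethylpent-3-enamide | CC(C)=C[C@@H](O[Si](C)(C)C(C)(C)C)C(=O)N(C)OC | intermediate
35 | (4R)-4-(tert-butyldimethylsilyloxy)-6-methylhept-5-en-3-one | CC(C)=C[C@@H](O[Si](C)(C)C(C)(C)C)C(=O)CC | intermediate
36 | (S)-1-amino-2-(methoxymethyl)pyrrolidine (SAMP) | COC[C@@H]1CCCN1N | starting material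
37 | SAMP hydrazone of 35 | CC(C)=C[C@@H](O[Si](C)(C)C(C)(C)C)C(CC)=NN1CCC[C@H]1COC | intermediate
38 | lithium azaenolate of 37 (E at C8'=C9') | CC(C)=C[C@@H](O[Si](C)(C)C(C)(C)C)/C(=C\C)N([Li])N1CCC[C@H]1COC | intermediate
39 | SAMP hydrazone of 40 | CC(C)=C[C@@H](O[Si](C)(C)C(C)(C)C)C(=NN1CCC[C@H]1COC)[C@@H](C)CCC/C(C)=C/CC[C@]2(C)CCc3cc(O[Si](C)(C)C(C)(C)C)cc(C)c3O2 | intermediate
40 | (2R,3'E,8'S,10'R)-6,10'-bis-O-TBS ketone | CC(C)=C[C@@H](O[Si](C)(C)C(C)(C)C)C(=O)[C@@H](C)CCC/C(C)=C/CC[C@]1(C)CCc2cc(O[Si](C)(C)C(C)(C)C)cc(C)c2O1 | intermediate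
41 | CNP0273237.1, (2R,3'E,8'S,10'R) | CC(C)=C[C@@H](O)C(=O)[C@@H](C)CCC/C(C)=C/CC[C@]1(C)CCc2cc(O)cc(C)c2O1 | target

**Step count**
Total step count: 24. Longest linear sequence: 17 steps (1–6, 8–15, 22–24, from geraniol).

**Steps most likely to fail**

1. Step 8 (bears the label Proposed new method).
- What may go wrong: the hindered tertiary alkoxide may add to the carbene carbon more slowly than the acyloxycarbene decays. It may also add to the methylene terminus in a conjugate sense, or take over the acyl group.
- Fallback with known chemistry, from compound 9 (with 11) back to compound 19: the O1–C8a bond is made intramolecularly. Cr(CO)5(THF), generated by irradiation of 11 in THF, converts the terminal alkyne of 9 through its vinylidene complex into the cyclic carbene complex pentacarbonyl[(6S)-6-methyl-6-(4-methylpent-3-enyl)oxan-2-ylidene]chromium F1. This is an alkynol cycloisomerisation, and here the two alkyne carbons become C8a and C4a.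
- Deprotonation of the acidic C4a–H (n-BuLi, −78 °C) and Eschenmoser's salt give the Mannich base, the 3-(dimethylaminomethyl)oxan-2-ylidene complex F2. It loses dimethylamine on silica to give the 3-methyleneoxan-2-ylidene complex F3.
- An intermolecular Dötz benzannulation of F3 with tributyl(prop-1-ynyl)stannane puts the bulky tin group next to the new phenol and the methyl group on C8. The resulting (2R)-2,8-dimethyl-2-(4-methylpent-3-enyl)-7-(tributylstannyl)chroman-6-ol F4 is protodestannylated on silica gel to 19.

2. Step 9 (key step).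
- What may go wrong: the tertiary alkoxy group may be lost by ionisation or elimination before CO dissociates. Intermolecular alkyne insertion may lead to oligomerisation, or the vinylcarbene may collapse without CO insertion.
- Fallback from compound 9 back to compound 19: the benzannulation is run intermolecularly with its natural regiochemistry, and the pyran is closed afterwards. Pentacarbonyl[(2E)-1-methoxybut-2-enylidene]chromium F5 is made from (E)-1-bromopropene, t-BuLi, 11 and Me3OBF4. It is heated with 9 in THF and freed from chromium with air.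
- The alkyne substituent then ends up next to the CO-derived hydroxyl and the propenyl methyl on its other side. This gives 2-[(3R)-3-hydroxy-3,7-dimethyloct-6-enyl]-4-methoxy-6-methylphenol F6.
- Selective phenol triflation (PhNTf2, K2CO3) gives the aryl triflate F7. An intramolecular Buchwald–Hartwig C–O coupling of the tertiary alcohol (Pd(OAc)2, bulky biarylphosphine, Cs2CO3, toluene) closes O1–C8a without touching the C2–O bond and gives (2R)-6-methoxy-2,8-dimethyl-2-(4-methylpent-3-enyl)chroman F8. Thiolate demethylation (NaSEt, DMF, heat) gives 19.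

3. Step 22.
- What may go wrong: competing metalation on the C10' side would erode that centre. Substitution on the unactivated iodide may be slow, or the facial bias may weaken if the resident C10' centre opposes the auxiliary. The crowded hydrazone may also resist formation (step 21) or hydrolysis (step 23).
- Fallback from compounds 24 and 33 back to compound 41: C8' is set by the C10' centre in an aldol reaction. Dess–Martin oxidation of 24 gives the C7' aldehyde F9.
- Excess EtMgBr converts 33 into (4R)-4-hydroxy-6-methylhept-5-en-3-one F10, and Bz2O/DMAP gives its benzoate F11.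
- A Paterson anti-aldol reaction (c-Hex2BCl, Me2NEt, Et2O; then F9) should give the (7'S,8'S,10'R) adduct F12 through the (E)-enol borinate.
- PhOC(S)Cl/pyridine gives the thionocarbonate F13. A Barton–McCombie reduction follows, run at ambient temperature with Et3B/air and concentrated Bu3SnH so that hydrogen transfer outruns 5-exo closure of the C7' radical onto C11'=C12'. It gives the 7'-deoxy benzoate F14.
- Brief methanolysis (K2CO3, MeOH, 0 °C, Ar) gives the 10'-alcohol F15, and TBAF/AcOH gives 41.

**Further compounds**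
F1 | step 8 | pentacarbonyl[(6S)-6-methyl-6-(4-methylpent-3-enyl)oxan-2-ylidene]chromium | CC(C)=CCC[C@]1(C)CCCC(=[Cr](=C=O)(=C=O)(=C=O)(=C=O)=C=O)O1
F2 | step 8 | 3-(dimethylaminomethyl) derivative of F1 (C3 epimers) | CC(C)=CCC[C@]1(C)CCC(CN(C)C)C(=[Cr](=C=O)(=C=O)(=C=O)(=C=O)=C=O)O1
F3 | step 8 | pentacarbonyl[(6R)-6-methyl-3-methylene-6-(4-methylpent-3-enyl)oxan-2-ylidene]chromium | CC(C)=CCC[C@]1(C)CCC(=C)C(=[Cr](=C=O)(=C=O)(=C=O)(=C=O)=C=O)O1
F4 | step 8 | (2R)-2,8-dimethyl-2-(4-methylpent-3-enyl)-7-(tributylstannyl)chroman-6-ol | CC(C)=CCC[C@]1(C)CCc2cc(O)c([Sn](CCCC)(CCCC)CCCC)c(C)c2O1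
F5 | step 9 | pentacarbonyl[(2E)-1-methoxybut-2-enylidene]chromium | C/C=C/C(OC)=[Cr](=C=O)(=C=O)(=C=O)(=C=O)=C=O
F6 | step 9 | 2-[(3R)-3-hydroxy-3,7-dimethyloct-6-enyl]-4-methoxy-6-methylphenol | CC(C)=CCC[C@](O)(C)CCc1cc(OC)cc(C)c1O
F7 | step 9 | 2-[(3R)-3-hydroxy-3,7-dimethyloct-6-enyl]-4-methoxy-6-methylphenyl triflate | CC(C)=CCC[C@](O)(C)CCc1cc(OC)cc(C)c1OS(=O)(=O)C(F)(F)F
F8 | step 9 | (2R)-6-methoxy-2,8-dimethyl-2-(4-methylpent-3-enyl)chroman | CC(C)=CCC[C@]1(C)CCc2cc(OC)cc(C)c2O1
F9 | step 22 | (4E)-7-[(2R)-6-(tert-butyldimethylsilyloxy)-2,8-dimethylchroman-2-yl]-4-methylhept-4-enal | O=CCC/C(C)=C/CC[C@]1(C)CCc2cc(O[Si](C)(C)C(C)(C)C)cc(C)c2O1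
F10 | step 22 | (4R)-4-hydroxy-6-methylhept-5-en-3-one | CC(C)=C[C@@H](O)C(=O)CC
F11 | step 22 | (4R)-2-methyl-5-oxohept-2-en-4-yl benzoate | CC(C)=C[C@@H](OC(=O)c1ccccc1)C(=O)CC
F12 | step 22 | (7'S,8'S,10'R)-10'-benzoyloxy-7'-hydroxy-9'-oxo aldol adduct, 6-O-TBS | CC(C)=C[C@@H](OC(=O)c1ccccc1)C(=O)[C@@H](C)[C@@H](O)CC/C(C)=C/CC[C@]2(C)CCc3cc(O[Si](C)(C)C(C)(C)C)cc(C)c3O2
F13 | step 22 | 7'-O-(phenoxythiocarbonyl) derivative of F12 | CC(C)=C[C@@H](OC(=O)c1ccccc1)C(=O)[C@@H](C)[C@@H](OC(=S)Oc1ccccc1)CC/C(C)=C/CC[C@]2(C)CCc3cc(O[Si](C)(C)C(C)(C)C)cc(C)c3O2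
F14 | step 22 | (8'S,10'R)-10'-benzoyloxy-9'-oxo compound, 6-O-TBS | CC(C)=C[C@@H](OC(=O)c1ccccc1)C(=O)[C@@H](C)CCC/C(C)=C/CC[C@]2(C)CCc3cc(O[Si](C)(C)C(C)(C)C)cc(C)c3O2
F15 | step 22 | 6-O-TBS ether of 41 | CC(C)=C[C@@H](O)C(=O)[C@@H](C)CCC/C(C)=C/CC[C@]1(C)CCc2cc(O[Si](C)(C)C(C)(C)C)cc(C)c2O1
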